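**Plan**

- Retrosynthesis: take off the methacrylate, the acetate and the silyl groups; cut C2=C3 (ring-closing metathesis); cut the lactone bonds O–C6 and C11–C12, which takes out CO2; cut C9–C10 (alkenyllithium alkylation), C8–C9 (halomethyl ketone from an ester) and C6–C7 (titanium-mediated alkynoate–aldehyde coupling).
- Forward: an epoxy aldehyde (C2–C6, C15) and an alkynoate (C7, C8, C11, C13) give the open chain with the C7=C11 double bond; C9 and the C10/C14/C1/C2 dienol are added and epoxidised; the butenolide ring (O, C12, C11, C7, C6) is then closed with CO2; the ten-membered carbocycle is closed last and the two esters are put on.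
- Feature used by the key event: C11 (vinylic, carried as C–Br) and the allylic carbinol carbon C6 (between the C4–C5 oxirane and C7) are held cis on the tetrasubstituted C7=C11 double bond. C11 can be made a nucleophile and C6 an electrophile, so one CO2 bridges them with its carbon and one oxygen.
- Stereochemistry: C4/C5 and C10/C1 from two Sharpless epoxidations; C6 from Felkin–Anh addition followed by two inversions; C8 from CBS reduction; C7=C11 geometry from a five-membered oxatitanacycle; C2=C3 Z from the ring size.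

Key step: step 17

Remark: atoms are numbered as in the germacrane skeleton of the target (C1–C10 ring carbons, C11–C13 lactone side carbons, C14 hydroxymethyl carbon, C15 methyl carbon). TBS = tert-butyldimethylsilyl, TES = triethylsilyl, TBDPS = tert-butyldiphenylsilyl. Compounds 1, 5, 6, 13, 17, 18 and 28 are taken as commercial. CIP descriptors change along the route where substituent priorities change; the SMILES strings are definitive.

Step 1
Reactants: 1 (2Z)-3-methylpent-2-en-4-yn-1-ol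
Product: 2 (2Z)-3-methylpenta-2,4-dien-1-ol
Conditions: H2 (1 atm), Pd/CaCO3 poisoned with Pb(OAc)2, quinoline, EtOAc, 0 °C
Reagents that add atoms: none
Why: Lindlar semihydrogenation should stop at the terminal alkene and leave the trisubstituted Z alkene untouched, so the vinyl group is in place before any oxirane exists.

Step 2
Reactants: 2 (2Z)-3-methylpenta-2,4-dien-1-ol
Product: 3 [(2S,3R)-3-ethenyl-3-methyloxiran-2-yl]methanol
Conditions: Ti(OiPr)4 (cat.), L-(+)-diethyl tartrate, t-BuOOH, 4 Å molecular sieves, CH2Cl2, −20 °C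
Reagents that add atoms: tert-butyl hydroperoxide, CC(C)(C)OO
Why: Sharpless asymmetric epoxidation acts only on the alkene of the allylic alcohol, and L-(+)-tartrate control should deliver oxygen to the face that gives the 4R,5S oxirane (target numbering) with the vinyl group cis to the carbinol arm, as fixed by the Z alkene.

Step 3
Reactants: 3 [(2S,3R)-3-ethenyl-3-methyloxiran-2-yl]methanol
Product: 4 (2R,3R)-3-ethenyl-3-methyloxirane-2-carbaldehyde
Conditions: Dess–Martin periodinane, NaHCO3, CH2Cl2, 0 °C; used as a solution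
Reagents that add atoms: none
Why: Buffered Dess–Martin oxidation should give the volatile epoxy aldehyde without epimerisation at the α-carbon (the new descriptor at that carbon is only a priority change).

Step 4
Reactants: 5 tert-butyldimethyl(prop-2-yn-1-yloxy)silane; 6 methyl chloroformate
Product: 8 methyl 4-(TBSO)but-2-ynoate, via lithium acetylide 7 (not isolated)
Conditions: n-BuLi, THF, −78 °C; then 6, −78 → 0 °C
Reagents that add atoms: methyl chloroformate, COC(=O)Cl; n-butyllithium, [Li]CCCC (lithium of 7 only)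
Why: Acylation of a lithium acetylide with a chloroformate is the standard route to 2-alkynoates.

Step 5
Reactants: 8 methyl 4-(TBSO)but-2-ynoate; 4 (2R,3R)-3-ethenyl-3-methyloxirane-2-carbaldehyde
Product: 11 methyl (2E)-3-bromo-4-(TBSO)-2-[(S)-hydroxy[(2S,3R)-3-ethenyl-3-methyloxiran-2-yl]methyl]but-2-enoate, via titanacyclopropene 9 (not isolated), via oxatitanacyclopentene 10 (not isolated)
Conditions: Ti(OiPr)4, i-PrMgCl (2 equiv), Et2O, −78 → −50 °C; then 4, −78 °C; then N-bromosuccinimide, −78 → 0 °C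
Reagents that add atoms: N-bromosuccinimide, O=C1CCC(=O)N1Br; titanium tetraisopropoxide, CC(C)O[Ti](OC(C)C)(OC(C)C)OC(C)C (titanium and isopropoxide groups of 9 and 10 only)
Why: In this low-valent titanium alkoxide-mediated alkyne–aldehyde coupling the alkynoate complex 9 should insert the aldehyde at the ester-bearing carbon (Baylis–Hillman-type regiochemistry), the five-membered ring of 10 holds the remaining C–Ti bond cis to the new carbinol so that bromodemetalation puts Br on C11 cis to C6, and Felkin–Anh attack anti to the oxirane C–O bond of 4 should set the 6S carbinol.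

Step 6
Reactants: 11 methyl (2E)-3-bromo-4-(TBSO)-2-[(S)-hydroxy[(2S,3R)-3-ethenyl-3-methyloxiran-2-yl]methyl]but-2-enoate
Product: 12 methyl (2E)-3-bromo-4-(TBSO)-2-[(S)-[(2S,3R)-3-ethenyl-3-methyloxiran-2-yl](TESO)methyl]but-2-enoate
Conditions: TESOTf, 2,6-lutidine, CH2Cl2, −78 °C
Reagents that add atoms: triethylsilyl triflate, CC[Si](CC)(CC)OS(=O)(=O)C(F)(F)F
Why: Triflate silylation masks the hindered C6 hydroxyl through the organolithium steps and keeps it distinguishable from the C8 hydroxyl made next.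

Step 7
Reactants: 12 methyl (2E)-3-bromo-4-(TBSO)-2-[(S)-[(2S,3R)-3-ethenyl-3-methyloxiran-2-yl](TESO)methyl]but-2-enoate; 13 diiodomethane
Product: 14 (3E)-4-bromo-5-(TBSO)-3-[(S)-[(2S,3R)-3-ethenyl-3-methyloxiran-2-yl](TESO)methyl]-1-iodopent-3-en-2-one
Conditions: MeLi·LiBr, THF/Et2O, −78 °C; NH4Cl quench at −78 °C
Reagents that add atoms: diiodomethane, ICI
Why: Iodomethyllithium made in the flask by iodine–lithium exchange acylates at the ester carbonyl and the tetrahedral adduct survives until the cold quench, so the halomethyl ketone (C8 carbonyl, C9 iodide) should form without over-addition.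

Step 8
Reactants: 14 (3E)-4-bromo-5-(TBSO)-3-[(S)-[(2S,3R)-3-ethenyl-3-methyloxiran-2-yl](TESO)methyl]-1-iodopent-3-en-2-one
Product: 15 (2R)-4-bromo-5-(TBSO)-3-[(S)-[(2S,3R)-3-ethenyl-3-methyloxiran-2-yl](TESO)methyl]-1-iodopent-3-en-2-ol (Br cis to C6)
Conditions: (R)-2-methyl-CBS-oxazaborolidine (cat.), BH3·SMe2, THF, −30 °C
Reagents that add atoms: none
Why: Corey–Bakshi–Shibata reduction with the (R)-catalyst treats the tetrasubstituted alkenyl group as the large and CH2I as the small substituent and should place the C8 oxygen as in the target (the descriptor is R here only because of the iodine).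

Step 9
Reactants: 15 (2R)-4-bromo-5-(TBSO)-3-[(S)-[(2S,3R)-3-ethenyl-3-methyloxiran-2-yl](TESO)methyl]-1-iodopent-3-en-2-ol
Product: 16 (2R)-4-bromo-2,5-bis(TBSO)-3-[(S)-[(2S,3R)-3-ethenyl-3-methyloxiran-2-yl](TESO)methyl]-1-iodopent-3-ene (Br cis to C6)
Conditions: TBSOTf, 2,6-lutidine, CH2Cl2, −78 → 0 °C
Reagents that add atoms: tert-butyldimethylsilyl triflate, CC(C)(C)[Si](C)(C)OS(=O)(=O)C(F)(F)F
Why: Triflate silylation under weakly basic conditions protects the C8 alcohol without closing the iodohydrin to an oxirane.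

Step 10
Reactants: 17 prop-2-yn-1-ol; 18 bromoethene
Product: 19 pent-4-en-2-yn-1-ol
Conditions: PdCl2(PPh3)2 (cat.), CuI (cat.), i-Pr2NH, THF, 0 °C → rt
Reagents that add atoms: none
Why: Sonogashira coupling of a terminal alkyne with a vinyl bromide gives the conjugated enyne directly.

Step 11
Reactants: 19 pent-4-en-2-yn-1-ol
Product: 20 (2E)-2-(tributylstannyl)penta-2,4-dien-1-ol
Conditions: Bu3SnH, Mo(CO)3(CNtBu)3 (cat.), hydroquinone, THF, 55 °C
Reagents that add atoms: tributyltin hydride, CCCC[SnH](CCCC)CCCC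
Why: Molybdenum-catalysed hydrostannation of propargylic alcohols is a syn addition that places tin on the alkyne carbon next to the carbinol carbon, so the hydroxymethyl group should end cis to the vinyl group as the C1–C10 geometry requires.

Step 12
Reactants: 20 (2E)-2-(tributylstannyl)penta-2,4-dien-1-ol; 16 (2R)-4-bromo-2,5-bis(TBSO)-3-[(S)-[(2S,3R)-3-ethenyl-3-methyloxiran-2-yl](TESO)methyl]-1-iodopent-3-ene
Product: 22 (2Z)-2-[(2S)-4-bromo-2,5-bis(TBSO)-3-[(S)-[(2S,3R)-3-ethenyl-3-methyloxiran-2-yl](TESO)methyl]pent-3-en-1-yl]penta-2,4-dien-1-ol (Br cis to C6), via dilithio dienolate 21 (not isolated)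
Conditions: n-BuLi (2.1 equiv), THF, −78 → −30 °C; then 16, HMPA, −78 → −40 °C
Reagents that add atoms: n-butyllithium, [Li]CCCC (lithium of 21 only)
Why: Tin–lithium exchange and SN2 alkylation of the alkenyllithium by the primary iodide both retain the alkene geometry and form C9–C10, while the alkenyl bromide, the silyl ethers and the oxirane should be inert to an alkenyllithium at low temperature.

Step 13
Reactants: 22 (2Z)-2-[(2S)-4-bromo-2,5-bis(TBSO)-3-[(S)-[(2S,3R)-3-ethenyl-3-methyloxiran-2-yl](TESO)methyl]pent-3-en-1-yl]penta-2,4-dien-1-ol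
Product: 23 [(2S,3R)-2-[(2S)-4-bromo-2,5-bis(TBSO)-3-[(S)-[(2S,3R)-3-ethenyl-3-methyloxiran-2-yl](TESO)methyl]pent-3-en-1-yl]-3-ethenyloxiran-2-yl]methanol (Br cis to C6)
Conditions: Ti(OiPr)4, L-(+)-diethyl tartrate, t-BuOOH, 4 Å molecular sieves, CH2Cl2, −20 °C
Reagents that add atoms: tert-butyl hydroperoxide, CC(C)(C)OO
Why: Sharpless asymmetric epoxidation acts only on the alkene of the free allylic alcohol, and L-(+)-tartrate control should set 10S and 1R with the hydroxymethyl group cis to the vinyl group.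

Step 14
Reactants: 23 [(2S,3R)-2-[(2S)-4-bromo-2,5-bis(TBSO)-3-[(S)-[(2S,3R)-3-ethenyl-3-methyloxiran-2-yl](TESO)methyl]pent-3-en-1-yl]-3-ethenyloxiran-2-yl]methanol
Product: 24 14-O-TBDPS ether of 23
Conditions: TBDPSCl, imidazole, CH2Cl2, 0 °C → rt
Reagents that add atoms: tert-butyldiphenylsilyl chloride, CC(C)(C)[Si](Cl)(c1ccccc1)c1ccccc1
Why: Silylation of the only free hydroxyl with the robust TBDPS group keeps O14 masked until the last step.

Step 15
Reactants: 24 14-O-TBDPS ether of 23
Product: 25 C6 alcohol obtained from 24 by loss of the TES group (6S)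
Conditions: HF·pyridine, pyridine, THF, 0 °C
Reagents that add atoms: none
Why: Buffered fluoride cleaves the triethylsilyl ether much faster than the tert-butyl-substituted silyl ethers, so only the C6 hydroxyl should be freed.

Step 16
Reactants: 25 C6 alcohol obtained from 24 by loss of the TES group (6S)
Product: 27 C6 chloride of 25 (6R; OH replaced by Cl with inversion), via mesylate 26 (not isolated)
Conditions: MsCl, Et3N, CH2Cl2, −40 °C; then LiCl, DMF, 0 °C → rt
Reagents that add atoms: methanesulfonyl chloride, CS(=O)(=O)Cl (mesyl group of 26 only); lithium chloride, [Li+].[Cl-]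
Why: Mesylation followed by SN2 displacement with chloride inverts C6 to the allylic chloride, a leaving group that tolerates the organolithium of the next step and is displaced there once more with inversion.

Step 17
Reactants: 27 C6 chloride of 25 (6R); 28 carbon dioxide
Product: 31 (5S)-3-[(TBSO)methyl]-4-[(1S)-1-(TBSO)-2-[(2S,3R)-2-[(TBDPSO)methyl]-3-ethenyloxiran-2-yl]ethyl]-5-[(2S,3R)-3-ethenyl-3-methyloxiran-2-yl]furan-2(5H)-one, via alkenyllithium 29 (not isolated), via lithium carboxylate 30 (not isolated)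
Conditions: t-BuLi (2.05 equiv), THF/Et2O, −100 °C; CO2 (dry gas), −100 → 0 °C; then DMF, 40 °C
Reagents that add atoms: carbon dioxide, O=C=O; tert-butyllithium, [Li]C(C)(C)C (lithium of 29 and 30 only)
Why: Bromine–lithium exchange at C11 with retention gives alkenyllithium 29, which adds to CO2 to form the C11–C12 bond (carboxylate 30), and on warming in DMF the carboxylate oxygen displaces the allylic chloride at C6 to form the O–C6 bond. The closest known reaction types are the carboxylation of alkenyllithiums and the lactonisation of halo carboxylates by intramolecular O-alkylation. The butenolide ring (O, C12, C11, C7, C6) closes in the 5-exo-tet mode. C6 is set by SN2 inversion of the 6R chloride, itself made with inversion from the Felkin alcohol, so the lactone oxygen should end anti to the C4–C5 oxirane oxygen as in the target, and no other stereocentre is touched. The step needs the exchange to outrun attack of t-BuLi on the allylic chloride and the vinyl oxiranes, which the very fast exchange at −100 °C with two equivalents should secure; it also needs O-alkylation at C6 only, which the tetrasubstituted C7=C11 bond secures by holding C12 cis to C6 (attack at C5 would need a six-membered ring through an unactivated oxirane opening, and C8 is out of reach).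

Step 18
Reactants: 31 (5S)-3-[(TBSO)methyl]-4-[(1S)-1-(TBSO)-2-[(2S,3R)-2-[(TBDPSO)methyl]-3-ethenyloxiran-2-yl]ethyl]-5-[(2S,3R)-3-ethenyl-3-methyloxiran-2-yl]furan-2(5H)-one
Product: 32 (1R,4R,5S,6S,8S,10S)-8,13-bis(TBSO)-14-(TBDPSO)-1,10:4,5-diepoxygermacra-2Z,7(11)-dien-12,6-olide
Conditions: second-generation Grubbs catalyst (10 mol %), toluene (1 mM), 80 °C
Reagents that add atoms: none
Why: Ring-closing metathesis joins the two monosubstituted vinyl groups, the only alkenes the catalyst can load onto, and a ten-membered ring between the two oxiranes should accommodate only the cis alkene, so C2=C3 should form Z.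

Step 19
Reactants: 32 (1R,4R,5S,6S,8S,10S)-8,13-bis(TBSO)-14-(TBDPSO)-1,10:4,5-diepoxygermacra-2Z,7(11)-dien-12,6-olide
Product: 33 (1R,4R,5S,6S,8S,10S)-14-(TBDPSO)-1,10:4,5-diepoxy-8,13-dihydroxygermacra-2Z,7(11)-dien-12,6-olide
Conditions: HF·pyridine, pyridine, THF, 0 °C → rt
Reagents that add atoms: none
Why: Buffered acidic fluoride should remove the two TBS ethers while the more acid-stable primary TBDPS ether survives.

Step 20
Reactants: 33 (1R,4R,5S,6S,8S,10S)-14-(TBDPSO)-1,10:4,5-diepoxy-8,13-dihydroxygermacra-2Z,7(11)-dien-12,6-olide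
Product: 34 (1R,4R,5S,6S,8S,10S)-13-acetoxy-14-(TBDPSO)-1,10:4,5-diepoxy-8-hydroxygermacra-2Z,7(11)-dien-12,6-olide
Conditions: AcCl, 2,4,6-collidine, CH2Cl2, −78 °C
Reagents that add atoms: acetyl chloride, CC(Cl)=O
Why: Low-temperature acylation with a hindered base should be selective for the primary C13 hydroxyl over the hindered secondary C8 hydroxyl.

Step 21
Reactants: 34 (1R,4R,5S,6S,8S,10S)-13-acetoxy-14-(TBDPSO)-1,10:4,5-diepoxy-8-hydroxygermacra-2Z,7(11)-dien-12,6-olide
Product: 35 (1R,4R,5S,6S,8S,10S)-13-acetoxy-14-(TBDPSO)-1,10:4,5-diepoxy-8-(methacryloyloxy)germacra-2Z,7(11)-dien-12,6-olide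
Conditions: methacryloyl chloride, Et3N, DMAP (cat.), CH2Cl2, 0 °C
Reagents that add atoms: methacryloyl chloride, C=C(C)C(Cl)=O
Why: DMAP-catalysed acylation should esterify the remaining secondary alcohol without touching the oxiranes or the lactone.

Step 22
Reactants: 35 (1R,4R,5S,6S,8S,10S)-13-acetoxy-14-(TBDPSO)-1,10:4,5-diepoxy-8-(methacryloyloxy)germacra-2Z,7(11)-dien-12,6-olide
Product: 36 (1R,4R,5S,6S,8S,10S)-13-acetoxy-1,10:4,5-diepoxy-14-hydroxy-8-(methacryloyloxy)germacra-2Z,7(11)-dien-12,6-olide (CNP0207684.1)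
Conditions: HF·pyridine, pyridine, THF, rt
Reagents that add atoms: none
Why: Buffered fluoride desilylation frees O14 under conditions that should leave both esters, the butenolide and the vinyl oxiranes intact.

**Compound list**

1 | (2Z)-3-methylpent-2-en-4-yn-1-ol | OC/C=C(/C)C#C | starting material
2 | (2Z)-3-methylpenta-2,4-dien-1-ol | OC/C=C(/C)C=C | intermediate
3 | [(2S,3R)-3-ethenyl-3-methyloxiran-2-yl]methanol | OC[C@@H]1O[C@]1(C)C=C | intermediate
4 | (2R,3R)-3-ethenyl-3-methyloxirane-2-carbaldehyde | O=C[C@@H]1O[C@]1(C)C=C | intermediate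
5 | tert-butyldimethyl(prop-2-yn-1-yloxy)silane | C#CCO[Si](C)(C)C(C)(C)C | starting material
6 | methyl chloroformate | COC(=O)Cl | starting material
7 | lithium acetylide of 5 | [Li]C#CCO[Si](C)(C)C(C)(C)C | intermediate
8 | methyl 4-(TBSO)but-2-ynoate | COC(=O)C#CCO[Si](C)(C)C(C)(C)C | intermediate
9 | diisopropoxytitanacyclopropene of 8 | COC(=O)C1=C(CO[Si](C)(C)C(C)(C)C)[Ti]1(OC(C)C)OC(C)C | intermediate
10 | oxatitanacyclopentene from 9 and 4 (Ti–O–C6 and Ti–C11) | COC(=O)C1=C(CO[Si](C)(C)C(C)(C)C)[Ti](OC(C)C)(OC(C)C)O[C@@H]1[C@@H]1O[C@]1(C)C=C | intermediate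
11 | methyl (2E)-3-bromo-4-(TBSO)-2-[(S)-hydroxy[(2S,3R)-3-ethenyl-3-methyloxiran-2-yl]methyl]but-2-enoate | COC(=O)/C(=C(\CO[Si](C)(C)C(C)(C)C)Br)[C@H](O)[C@@H]1O[C@]1(C)C=C | intermediate
12 | C6 TES ether of 11 | COC(=O)/C(=C(\CO[Si](C)(C)C(C)(C)C)Br)[C@H](O[Si](CC)(CC)CC)[C@@H]1O[C@]1(C)C=C | intermediate
13 | diiodomethane | ICI | starting material
14 | iodomethyl ketone (C8 carbonyl, C9 iodide) from 12 | ICC(=O)/C(=C(\CO[Si](C)(C)C(C)(C)C)Br)[C@H](O[Si](CC)(CC)CC)[C@@H]1O[C@]1(C)C=C | intermediate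
15 | (8R)-iodohydrin from 14 | IC[C@H](O)/C(=C(\CO[Si](C)(C)C(C)(C)C)Br)[C@H](O[Si](CC)(CC)CC)[C@@H]1O[C@]1(C)C=C | intermediate
16 | C8 TBS ether of 15 | IC[C@H](O[Si](C)(C)C(C)(C)C)/C(=C(\CO[Si](C)(C)C(C)(C)C)Br)[C@H](O[Si](CC)(CC)CC)[C@@H]1O[C@]1(C)C=C | intermediate
17 | prop-2-yn-1-ol | C#CCO | starting material
18 | bromoethene | C=CBr | starting material
19 | pent-4-en-2-yn-1-ol | OCC#CC=C | intermediate
20 | (2E)-2-(tributylstannyl)penta-2,4-dien-1-ol | OC/C([Sn](CCCC)(CCCC)CCCC)=C\C=C | intermediate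
21 | lithium (2Z)-2-lithiopenta-2,4-dien-1-olate | [Li]OC/C([Li])=C\C=C | intermediate
22 | dienol from 21 and 16 (C9–C10 bond; 6S, 8S) | OC/C(=C\C=C)C[C@H](O[Si](C)(C)C(C)(C)C)/C(=C(\CO[Si](C)(C)C(C)(C)C)Br)[C@H](O[Si](CC)(CC)CC)[C@@H]1O[C@]1(C)C=C | intermediate
23 | (1R,10S)-epoxy alcohol from 22 | C=C[C@H]1O[C@]1(CO)C[C@H](O[Si](C)(C)C(C)(C)C)/C(=C(\CO[Si](C)(C)C(C)(C)C)Br)[C@H](O[Si](CC)(CC)CC)[C@@H]1O[C@]1(C)C=C | intermediate
24 | 14-O-TBDPS ether of 23 | C=C[C@H]1O[C@]1(CO[Si](c2ccccc2)(c2ccccc2)C(C)(C)C)C[C@H](O[Si](C)(C)C(C)(C)C)/C(=C(\CO[Si](C)(C)C(C)(C)C)Br)[C@H](O[Si](CC)(CC)CC)[C@@H]1O[C@]1(C)C=C | intermediate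
25 | (6S)-alcohol from 24 | C=C[C@H]1O[C@]1(CO[Si](c2ccccc2)(c2ccccc2)C(C)(C)C)C[C@H](O[Si](C)(C)C(C)(C)C)/C(=C(\CO[Si](C)(C)C(C)(C)C)Br)[C@H](O)[C@@H]1O[C@]1(C)C=C | intermediate
26 | (6S)-mesylate of 25 | C=C[C@H]1O[C@]1(CO[Si](c2ccccc2)(c2ccccc2)C(C)(C)C)C[C@H](O[Si](C)(C)C(C)(C)C)/C(=C(\CO[Si](C)(C)C(C)(C)C)Br)[C@H](OS(C)(=O)=O)[C@@H]1O[C@]1(C)C=C | intermediate
27 | (6R)-chloride from 25 | C=C[C@H]1O[C@]1(CO[Si](c2ccccc2)(c2ccccc2)C(C)(C)C)C[C@H](O[Si](C)(C)C(C)(C)C)/C(=C(\CO[Si](C)(C)C(C)(C)C)Br)[C@@H](Cl)[C@@H]1O[C@]1(C)C=C | intermediate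
28 | carbon dioxide | O=C=O | starting material
29 | C11 alkenyllithium from 27 | C=C[C@H]1O[C@]1(CO[Si](c2ccccc2)(c2ccccc2)C(C)(C)C)C[C@H](O[Si](C)(C)C(C)(C)C)/C(=C(\CO[Si](C)(C)C(C)(C)C)[Li])[C@@H](Cl)[C@@H]1O[C@]1(C)C=C | intermediate
30 | lithium C12 carboxylate from 29 | C=C[C@H]1O[C@]1(CO[Si](c2ccccc2)(c2ccccc2)C(C)(C)C)C[C@H](O[Si](C)(C)C(C)(C)C)/C(=C(\CO[Si](C)(C)C(C)(C)C)C(=O)O[Li])[C@@H](Cl)[C@@H]1O[C@]1(C)C=C | intermediate
31 | open-chain butenolide (6S) | C=C[C@H]1O[C@]1(CO[Si](c2ccccc2)(c2ccccc2)C(C)(C)C)C[C@H](O[Si](C)(C)C(C)(C)C)C2=C(CO[Si](C)(C)C(C)(C)C)C(=O)O[C@@H]2[C@@H]1O[C@]1(C)C=C | intermediate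
32 | macrocycle with 8-OTBS, 13-OTBS, 14-OTBDPS | CC(C)(C)[Si](C)(C)O[C@H]1C[C@@]2(CO[Si](c3ccccc3)(c3ccccc3)C(C)(C)C)O[C@@H]2/C=C\[C@@]2(C)O[C@H]2[C@H]2OC(=O)C(CO[Si](C)(C)C(C)(C)C)=C12 | intermediate
33 | 8,13-diol with 14-OTBDPS | O[C@H]1C[C@@]2(CO[Si](c3ccccc3)(c3ccccc3)C(C)(C)C)O[C@@H]2/C=C\[C@@]2(C)O[C@H]2[C@H]2OC(=O)C(CO)=C12 | intermediate
34 | 13-acetate of 33 | O[C@H]1C[C@@]2(CO[Si](c3ccccc3)(c3ccccc3)C(C)(C)C)O[C@@H]2/C=C\[C@@]2(C)O[C@H]2[C@H]2OC(=O)C(COC(C)=O)=C12 | intermediate
35 | 8-methacrylate of 34 | C=C(C)C(=O)O[C@H]1C[C@@]2(CO[Si](c3ccccc3)(c3ccccc3)C(C)(C)C)O[C@@H]2/C=C\[C@@]2(C)O[C@H]2[C@H]2OC(=O)C(COC(C)=O)=C12 | intermediate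
36 | CNP0207684.1 | C=C(C)C(=O)O[C@H]1C[C@@]2(CO)O[C@@H]2/C=C\[C@@]2(C)O[C@H]2[C@H]2OC(=O)C(COC(C)=O)=C12 | target

**Count and risks**

Total steps: 22. Longest linear sequence: 19 steps (1–3, 5–9, 12–22).

Step 12. What may go wrong: slow SN2 at the β-branched primary iodide, with the alkenyllithium acting instead as a base (elimination to an enol silyl ether) or opening the vinyl oxirane on warming. Fallback, from 16 back to 22: the iodide of 16 is displaced with CsOAc and 18-crown-6 in DMF to give the C9 acetate F1; DIBAL-H in CH2Cl2 at −78 °C cleaves it to the C9 alcohol F2; Tf2O with 2,6-di-tert-butylpyridine at −78 °C gives the C9 triflate F3, which should be alkylated by dianion 21 within minutes at −78 °C, returning to 22.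

Step 17. What may go wrong: attack of t-BuLi on the allylic chloride or the vinyl oxiranes before the exchange is complete, or ionisation and elimination of the chloride before the ring closes. Fallback, from 25 back to 31: alcohol 25 is deprotonated with MeLi, exchanged with t-BuLi at −100 °C and carboxylated with CO2; mild acidification gives the γ-hydroxy acid F4, which should lactonise at once by acyl substitution with retention at C6 (the 6S alcohol already has the target configuration), giving 31 without the chloride.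

Step 18. What may go wrong: oligomerisation by intermolecular metathesis, or no closure because the fused butenolide holds the two vinyl oxiranes apart. Fallback, from 27 back to 32: the more flexible open-chain chloride 27 is cyclised first (second-generation Hoveyda–Grubbs catalyst, toluene, high dilution) to the ten-membered bromo chloride F5; bromine–lithium exchange, CO2 and warming in DMF, as in step 17, then close the butenolide on the ring and give 32.

**Further compounds**

F1 | step 12 | C9 acetate from 16 (I replaced by OAc) | CC(=O)OC[C@H](O[Si](C)(C)C(C)(C)C)/C(=C(\CO[Si](C)(C)C(C)(C)C)Br)[C@H](O[Si](CC)(CC)CC)[C@@H]1O[C@]1(C)C=C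
F2 | step 12 | C9 alcohol from F1 | OC[C@H](O[Si](C)(C)C(C)(C)C)/C(=C(\CO[Si](C)(C)C(C)(C)C)Br)[C@H](O[Si](CC)(CC)CC)[C@@H]1O[C@]1(C)C=C
F3 | step 12 | C9 triflate from F2 | O=S(=O)(OC[C@H](O[Si](C)(C)C(C)(C)C)/C(=C(\CO[Si](C)(C)C(C)(C)C)Br)[C@H](O[Si](CC)(CC)CC)[C@@H]1O[C@]1(C)C=C)C(F)(F)F
F4 | step 17 | γ-hydroxy acid from 25 (Br replaced by CO2H) | C=C[C@H]1O[C@]1(CO[Si](c2ccccc2)(c2ccccc2)C(C)(C)C)C[C@H](O[Si](C)(C)C(C)(C)C)/C(=C(\CO[Si](C)(C)C(C)(C)C)C(=O)O)[C@H](O)[C@@H]1O[C@]1(C)C=C
F5 | step 18 | ten-membered (6R)-chloride with exocyclic C11 bromide from 27 | CC(C)(C)[Si](C)(C)O[C@H]1C[C@@]2(CO[Si](c3ccccc3)(c3ccccc3)C(C)(C)C)O[C@@H]2/C=C\[C@@]2(C)O[C@H]2[C@H](Cl)/C1=C(\Br)CO[Si](C)(C)C(C)(C)C
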